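We reckon this flask along its exposure, the time integral of c_X, not along the clock. We take the log-slope of L in a window to be k, the rate constant of L with X summed over its routes, times the mean c_X there.

| setting | blue | flask |
|---|---|---|
| L | 0.025 M | 0.050 M |
| X | 0.10 M | 0.100 M |
| remark | run made earlier |  |
| time |  | 2.0 d |

blue run (percent of the L charged)

| time / h | L / % | Z / % |
|---|---|---|
| 0.417 | 44.7 | 12.3 |
| 0.833 | 25.2 | 14.0 |
| 2.00 | 7.7 | 5.9 |
| 5.00 | 0.1 | 0.8 |

(readings scatter by 1 percentage point)

1. which holds at 2.0 d: what has brought the reaction to rest, or that it has not come to rest (X has run out first / all of L has reacted / it is still moving / forward and back rates have come level)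
2. part of the L gone at 2.0 d
3. the Z standing at 2.0 d, as a percentage of the L charged
4. the G standing at 2.0 d, as a percentage of the L charged

- the reaction counts as stopped when no species that holds the L changes by six tenths of a point or more over the second half of the time

There are two ways to see how c_X fell in the blue run. The log-slope of L is 1.93 /h up to 0.417 h and 1.02 /h from 0.833 h to 2.00 h, so the later mean c_X is 0.526 of the earlier. The balance of X, even with two X taken by every L, gives 0.676, more than the slopes allow. The later window ends on a reading of 7.7% that scatters by 1 percentage point, so this is a hint, but we follow it and let the balance be the one that cheats.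

Suppose X also decays by itself at first-order rate d. That loss equals d times the exposure, so it has a clock-free form. We name the toll d/k, the X lost by itself per e-fold of L. With 1.50 X per L, our assumption midway between one and two, the two windows give as a reading a toll of 0.0122 M and k of 22.8 /M/h. The half-life of X by this decay, as read, 2.49 h, is far shorter than the 2.0 d allowed, so we expect the 0.100 M of X charged to be used up in this flask and the flask to come to rest within that time. We look for the L left at which the cost meets the charge: with 8.33% of L left, adducts plus toll cost 0.0991 M against 0.100 M charged, so our own figure for conversion is 91.7%.

The forecast says otherwise: it is still moving, conversion 99.6%, Z 0.7%, G 2.5%, with the ground “These are still falling by about 1 point over the second day”.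

The flask gives: X has run out first, conversion 94.5%, Z 4.42%, G 55.4%.

    L + X → Z + D (k = 0.140 /M/min)
    L + X → G + D (k = 0.220 /M/min)
    X + Z → E + D (k = 0.450 /M/min)
    X + G → E + D (k = 0.00730 /M/min)
    X → J (k = 0.00440 /min)

In this flask, by 0.200 d, L stood at 7.37% and X, the limiting reagent, at 5.52% of its charge. By 1.00 d X stood at 0%, and L, Z and G held their values through 20.0 d. The toll times the e-folds of L gives 0.0354 M of X lost by itself, and J stands at 0.0354 M. In the neighbour flask charged with 0.060 M of X, L stands at 28.0% after 2.00 d, the toll gives 0.0155 M, and J stands at 0.0156 M.

The data were generated by integration for an exercise; scatter was added.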